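## Retrosynthetic overview
1. Target ⇒ its 5,7-di-O-methyl ether; the last step cleaves both aryl methyl ethers with BBr3.
2. Ring B (4-pyranone) ⇒ the saturated ketone 1-(2-hydroxy-4,6-dimethoxy-3,5-dimethylphenyl)hexadecan-1-one. One new aerobic palladium cascade makes the O1–C2 bond and the C2=C3 double bond. The palmitoyl chain maps as C1 = C4, C2 = C3, C3 = C2 and C4–C16 = tridecyl.
3. Aryl ketone ⇒ 1,3,5-trimethoxy-2,4-dimethylbenzene + palmitoyl chloride (Friedel–Crafts, C4–C4a bond), then chelation-controlled loss of one ortho methyl ether.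
4. Arene ⇒ 2,4,6-trimethoxytoluene + MeI; directed ortho-metalation installs the second ring methyl.
5. Ring order: benzene ring A is bought intact, and ring B is the only ring formed (step 4).

Assumption: the target SMILES holds no stereocentre and no stereogenic double bond, so it is one achiral compound and the request for a single enantiomer adds nothing beyond the constitution.

## Route

**Step 1**
Reactants: 1 2,4,6-trimethoxytoluene
Product: 3 1,3,5-trimethoxy-2,4-dimethylbenzene, via aryllithium 2 (not isolated)
Conditions: n-BuLi (1.2 equiv), TMEDA (1.2 equiv), THF, 0 °C to rt, 2 h; then MeI (1.5 equiv), 0 °C to rt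
Reagents that add atoms: iodomethane (MeI), CI
Why: Directed ortho-metalation followed by SN2 methylation: the two equivalent ring C–H bonds of 1 each lie between two methoxy groups that acidify them and bind lithium, so n-BuLi/TMEDA lithiates there rather than at the benzylic methyl, and aryllithium 2 is quenched cleanly by MeI; no stereocentre is formed.

**Step 2**
Reactants: 3 1,3,5-trimethoxy-2,4-dimethylbenzene; 4 hexadecanoyl chloride (palmitoyl chloride)
Product: 5 1-(2,4,6-trimethoxy-3,5-dimethylphenyl)hexadecan-1-one
Conditions: 4 (1.1 equiv), AlCl3 (1.3 equiv), CH2Cl2, −10 to 0 °C, 2 h; ice/1 M HCl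
Reagents that add atoms: hexadecanoyl chloride 4, CCCCCCCCCCCCCCCC(=O)Cl
Why: Friedel–Crafts acylation: 3 has a single free ring position that is ortho or para to all three methoxy donors, so the acylium ion from 4 and AlCl3 can only give 5, the ketone formed shuts down further attack, and the low temperature keeps the aryl methyl ethers intact; no stereocentre is formed.

**Step 3**
Reactants: 5 1-(2,4,6-trimethoxy-3,5-dimethylphenyl)hexadecan-1-one
Product: 7 1-(2-hydroxy-4,6-dimethoxy-3,5-dimethylphenyl)hexadecan-1-one, via dichloroboron chelate 6 (not isolated)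
Conditions: BCl3 (1.1 equiv, 1 M in CH2Cl2), CH2Cl2, −78 to 0 °C, 1.5 h; then H2O
Reagents that add atoms: none
Why: Chelation-controlled Lewis acid cleavage of an aryl methyl ether: BCl3 binds the ketone oxygen and a neighbouring methoxy oxygen in a six-membered ring, chloride removes that methyl group, the two ortho methoxy groups are equivalent by symmetry so one product results, and chelate 6 ties up the carbonyl so that the second ortho ether and the 4-methoxy group survive one equivalent of reagent at low temperature.

**Step 4**
Reactants: 7 1-(2-hydroxy-4,6-dimethoxy-3,5-dimethylphenyl)hexadecan-1-one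
Product: 10 5,7-dimethoxy-6,8-dimethyl-2-tridecyl-4H-chromen-4-one, via (E)-enone 8 (not isolated), via racemic chromanone 9 (not isolated)
Conditions: Pd(O2CCF3)2 (10 mol %), 4,5-diazafluoren-9-one (10 mol %), O2 (1 atm), DMSO/PhCl 1:1, 90 °C, 36 h
Reagents that add atoms: none
Why: Proposed new method: a phenol-anchored aerobic double dehydrogenative oxa-annulation in which one catalyst turns the saturated C16 ketone into the 4-pyranone ring: the ortho phenol of 7 replaces one trifluoroacetate on divalent palladium and holds the metal beside the α-CH2, the remaining trifluoroacetate removes an α-proton (concerted metalation–deprotonation) to give a six-membered O,C-chelated palladium enolate, β-hydride elimination releases (E)-enone 8, the phenol closes by 6-endo-trig oxa-Michael addition (catalysed by the released CF3CO2H, or as a Wacker-type oxypalladation) to racemic chromanone 9 and so makes the O1–C2 bond at what was an unactivated chain methylene, a second enolate palladation at C3 and β-hydride elimination of H-2 gives 10, O2 returns zerovalent palladium to the divalent state while the diazafluorenone ligand keeps it in solution, and the sequence stops at 10 because the vinylogous ester carbonyl of the chromone no longer enolises under these weakly acidic conditions, so the tridecyl chain stays saturated and the stereocentre of 9 is erased; the closest known reaction types are the aerobic palladium-catalysed α,β-dehydrogenation of acyclic aryl alkyl ketones and of chromanones with this catalyst and the palladium-catalysed oxidative cyclisation of 2'-hydroxydihydrochalcones to flavones (benzylic β-carbon), whereas the one-pot cascade on a purely aliphatic fatty chain carried by a hexasubstituted electron-rich ring has not been shown.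

**Step 5**
Reactants: 10 5,7-dimethoxy-6,8-dimethyl-2-tridecyl-4H-chromen-4-one
Product: 12 5,7-dihydroxy-6,8-dimethyl-2-tridecyl-4H-chromen-4-one, via bis(dibromoboryl) ether 11 (not isolated)
Conditions: BBr3 (5 equiv), CH2Cl2, −78 °C to rt, 12 h; then ice-water, rt, 1 h
Reagents that add atoms: none
Why: BBr3 cleavage of aryl methyl ethers: the 5-methoxy group falls fast through chelation to the C4 carbonyl, the 7-methoxy group is twisted out of conjugation by its two methyl neighbours and is therefore basic and readily cleaved, the chromone and the alkyl chain are inert to BBr3, and because the aryl part is symmetric any opening and reclosure of the pyranone would return the same compound; the target has no stereocentre.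

## Compound list
1 | 2,4,6-trimethoxytoluene (1,3,5-trimethoxy-2-methylbenzene) | Cc1c(OC)cc(OC)cc1OC | starting material
2 | (2,4,6-trimethoxy-3-methylphenyl)lithium, formed in the flask | Cc1c(OC)cc(OC)c([Li])c1OC | intermediate
3 | 1,3,5-trimethoxy-2,4-dimethylbenzene | Cc1c(OC)cc(OC)c(C)c1OC | intermediate
4 | hexadecanoyl chloride (palmitoyl chloride) | CCCCCCCCCCCCCCCC(=O)Cl | starting material
5 | 1-(2,4,6-trimethoxy-3,5-dimethylphenyl)hexadecan-1-one | CCCCCCCCCCCCCCCC(=O)c1c(OC)c(C)c(OC)c(C)c1OC | intermediate
6 | (2-hexadecanoyl-3,5-dimethoxy-4,6-dimethylphenoxy)dichloroborane, boron chelated by the ketone oxygen, formed in the flask | CCCCCCCCCCCCCCCC(=O)c1c(OB(Cl)Cl)c(C)c(OC)c(C)c1OC | intermediate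
7 | 1-(2-hydroxy-4,6-dimethoxy-3,5-dimethylphenyl)hexadecan-1-one | CCCCCCCCCCCCCCCC(=O)c1c(O)c(C)c(OC)c(C)c1OC | intermediate
8 | (E)-1-(2-hydroxy-4,6-dimethoxy-3,5-dimethylphenyl)hexadec-2-en-1-one, formed in the flask | CCCCCCCCCCCCC/C=C/C(=O)c1c(O)c(C)c(OC)c(C)c1OC | intermediate
9 | racemic 5,7-dimethoxy-6,8-dimethyl-2-tridecylchroman-4-one, formed in the flask | CCCCCCCCCCCCCC1CC(=O)c2c(OC)c(C)c(OC)c(C)c2O1 | intermediate
10 | 5,7-dimethoxy-6,8-dimethyl-2-tridecyl-4H-chromen-4-one | CCCCCCCCCCCCCc1cc(=O)c2c(OC)c(C)c(OC)c(C)c2o1 | intermediate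
11 | 5,7-bis[(dibromoboryl)oxy]-6,8-dimethyl-2-tridecyl-4H-chromen-4-one, formed in the flask | CCCCCCCCCCCCCc1cc(=O)c2c(OB(Br)Br)c(C)c(OB(Br)Br)c(C)c2o1 | intermediate
12 | 5,7-dihydroxy-6,8-dimethyl-2-tridecyl-4H-chromen-4-one (achiral) | CCCCCCCCCCCCCc1cc(=O)c2c(O)c(C)c(O)c(C)c2o1 | target

## Step count and risks
Total step count: 5.
Longest linear sequence: 5 (1 → 3 → 5 → 7 → 10 → 12).

**Risk 1, step 4 (the proposed new cascade).**
- The keto-phenolate may tie up palladium as an inert bis-chelate.
- α-Palladation of the twisted, di-ortho-substituted ketone may be slow.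
- Enone 8 may lose more hydrogen along the chain before it closes.
- The electron-rich ring may be oxidised.

The fallback is known chemistry: Baker–Venkataraman rearrangement, then acid cyclodehydration. It sets out from 3 and comes back at 10. It builds the C2–C3 bond by acyl transfer instead of oxidising C–H bonds. Compound 3 is acylated with acetyl chloride and AlCl3 (CH2Cl2, 0 °C) to 1-(2,4,6-trimethoxy-3,5-dimethylphenyl)ethan-1-one F1. BCl3 (1.1 equiv, CH2Cl2, −78 to 0 °C) turns it into (2-acetyl-3,5-dimethoxy-4,6-dimethylphenoxy)dichloroborane F2, which water hydrolyses to 1-(2-hydroxy-4,6-dimethoxy-3,5-dimethylphenyl)ethan-1-one F3. Tetradecanoyl chloride in pyridine with DMAP gives 2-acetyl-3,5-dimethoxy-4,6-dimethylphenyl tetradecanoate F4. t-BuOK in THF (0 °C to rt) moves the acyl group from oxygen to the acetyl carbon, and acidification gives 1-(2-hydroxy-4,6-dimethoxy-3,5-dimethylphenyl)hexadecane-1,3-dione F5. Catalytic H2SO4 in AcOH at 80 °C closes and dehydrates F5 to 10, which goes on to step 5.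

**Risk 2, step 2.**
- The acyl group enters between two methoxy groups and gives a crowded hexasubstituted ring.
- AlCl3 may cleave ethers unselectively.
- The crowded ketone may de-acylate.

The fallback reverses the polarity: a nucleophilic arene is used in a Weinreb ketone synthesis. It sets out from 3 and 4 and comes back at 5. Compound 4 with MeNH(OMe)·HCl and Et3N (CH2Cl2, 0 °C) gives N-methoxy-N-methylhexadecanamide F6. Compound 3 is lithiated at its only ring C–H with n-BuLi/TMEDA (THF, 0 °C to rt) to (2,4,6-trimethoxy-3,5-dimethylphenyl)lithium F7. This adds to F6 at −78 to 0 °C to give the chelated lithium 1-[methoxy(methyl)amino]-1-(2,4,6-trimethoxy-3,5-dimethylphenyl)hexadecan-1-olate F8 (racemic). A water quench collapses F8 to 5.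

**Risk 3, step 3.**
- All three methoxy groups of 5 are crowded, and BCl3 also attacks crowded ethers.
- The 4-methoxy group, or both ortho groups, may therefore be lost as well.

The fallback replaces selective deprotection with full deprotection and selective re-protection. It sets out from 5 and comes back at 7. BBr3 (6 equiv, CH2Cl2, −78 °C to rt) converts 5 into 1-{2,4,6-tris[(dibromoboryl)oxy]-3,5-dimethylphenyl}hexadecan-1-one F9, which water hydrolyses to 1-(2,4,6-trihydroxy-3,5-dimethylphenyl)hexadecan-1-one F10. Me2SO4 (2.1 equiv) and K2CO3 in refluxing acetone methylate the 4-hydroxyl and one of the two equivalent ortho hydroxyls. The last hydroxyl is held in a hydrogen bond to the ketone and stays free, which gives 7.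

## Further compounds
F1 | step 4 | 1-(2,4,6-trimethoxy-3,5-dimethylphenyl)ethan-1-one | CC(=O)c1c(OC)c(C)c(OC)c(C)c1OC
F2 | step 4 | (2-acetyl-3,5-dimethoxy-4,6-dimethylphenoxy)dichloroborane | CC(=O)c1c(OB(Cl)Cl)c(C)c(OC)c(C)c1OC
F3 | step 4 | 1-(2-hydroxy-4,6-dimethoxy-3,5-dimethylphenyl)ethan-1-one | CC(=O)c1c(O)c(C)c(OC)c(C)c1OC
F4 | step 4 | 2-acetyl-3,5-dimethoxy-4,6-dimethylphenyl tetradecanoate | CCCCCCCCCCCCCC(=O)Oc1c(C)c(OC)c(C)c(OC)c1C(C)=O
F5 | step 4 | 1-(2-hydroxy-4,6-dimethoxy-3,5-dimethylphenyl)hexadecane-1,3-dione | CCCCCCCCCCCCCC(=O)CC(=O)c1c(O)c(C)c(OC)c(C)c1OC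
F6 | step 2 | N-methoxy-N-methylhexadecanamide | CCCCCCCCCCCCCCCC(=O)N(C)OC
F7 | step 2 | (2,4,6-trimethoxy-3,5-dimethylphenyl)lithium | [Li]c1c(OC)c(C)c(OC)c(C)c1OC
F8 | step 2 | lithium 1-[methoxy(methyl)amino]-1-(2,4,6-trimethoxy-3,5-dimethylphenyl)hexadecan-1-olate (racemic) | CCCCCCCCCCCCCCCC(O[Li])(N(C)OC)c1c(OC)c(C)c(OC)c(C)c1OC
F9 | step 3 | 1-{2,4,6-tris[(dibromoboryl)oxy]-3,5-dimethylphenyl}hexadecan-1-one | CCCCCCCCCCCCCCCC(=O)c1c(OB(Br)Br)c(C)c(OB(Br)Br)c(C)c1OB(Br)Br
F10 | step 3 | 1-(2,4,6-trihydroxy-3,5-dimethylphenyl)hexadecan-1-one | CCCCCCCCCCCCCCCC(=O)c1c(O)c(C)c(O)c(C)c1O
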